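**Plan**

- Retrosynthesis: cut the C-2 ester (side-chain acid 29), then the carboxyl carbon of the acrylic acid (CO onto a vinyl triflate made from a C-1 acetyl group) and the C-4 methylidene (from a ketone). Ring B is then cut across the ring-fusion bond C-4a–C-8a and the C-1–C-2 bond in one [4+2] event; last come the C-6–C-7 bond and the two enone C=C bonds of the open chain.
- Enabling feature: in ring B the oxygen on C-2 and the sp2 carbon C-4 (a masked ketone) are 1,3-related and C-1 carries a carbonyl-derived carbon. This is the imprint of a 1-alkoxy-3-siloxydiene (C-2, C-3, C-4, C-4a) on an enoyl dienophile (C-1, C-8a); the C-7=C-8 alkene of ring A is the cis-alkene of the tether.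
- Forward: the open chain is joined by hydroalumination/iodination, B-alkyl Suzuki coupling, ynone formation, oxa-Michael addition and olefination. One intramolecular Diels–Alder reaction closes ring B and, through the tether, ring A. Methylenation, acyl-to-vinyl triflate conversion, esterification, carbonylation and deprotection finish the route.
- Stereochemistry: the four ring stereocentres arise together in the cycloaddition. Their relative configuration comes from the alkene geometries and the endo transition state, their absolute configuration from one bought stereocentre in (S)-4-benzyloxazolidinone 12. The side-chain (S) centre is bought in acetonide alcohol 25.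

Key step: step 9

Remark: soft enolisation in step 8 is taken to give the 8Z silyl enol ether (siloxy group cis to the chain), as is usual for 4-substituted 1-alkoxy-3-siloxydienes. TBS = tert-butyldimethylsilyl, TES = triethylsilyl, PMB = 4-methoxybenzyl; ring positions use octahydronaphthalene numbering (C-1 carries the acrylic acid, C-2 the ester oxygen, C-4 the methylidene, C-7 the CH2O group).

**Route**

Step 1
Reactants: 1 4-(TBS-oxy)but-2-yn-1-ol
Product: 3 (2Z)-4-(TBS-oxy)-3-iodobut-2-en-1-ol, via cyclic vinylalanate 2 (not isolated)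
Conditions: NaAlH2(OCH2CH2OMe)2, THF, 0 °C to rt; EtOAc; then I2, THF, −78 to 0 °C
Reagents that add atoms: iodine, II
Why: Hydroxyl-directed trans-hydroalumination of the propargylic alcohol puts aluminium on the distal alkyne carbon inside a five-membered alkoxyalanate, and iodinolysis with retention should give the Z iodoalkene in which the silyloxymethyl group is trans to the hydroxymethyl group.

Step 2
Reactants: 4 methyl but-3-enoate; 3 (2Z)-4-(TBS-oxy)-3-iodobut-2-en-1-ol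
Product: 6 methyl (5E)-7-hydroxy-5-(TBS-oxymethyl)hept-5-enoate, via alkylborane 5 (not isolated)
Conditions: 9-BBN, THF, 0 °C to rt; then 3, Pd(dppf)Cl2 (5 mol%), AsPh3, aq. Cs2CO3, DMF, rt
Reagents that add atoms: none
Why: Anti-Markovnikov hydroboration leaves the ester alone, and the B-alkyl Suzuki–Miyaura coupling replaces iodine with retention, so the ester chain ends up cis to the CH2OH-bearing carbon as ring A will require.

Step 3
Reactants: 6 methyl (5E)-7-hydroxy-5-(TBS-oxymethyl)hept-5-enoate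
Product: 8 (7E)-9-hydroxy-7-(TBS-oxymethyl)non-7-en-1-yn-3-one, via Weinreb amide 7 (not isolated)
Conditions: MeNH(OMe)·HCl, i-PrMgCl, THF, −20 °C; then HC≡CMgBr, −20 to 0 °C; inverse quench into cold aq. NaHSO4
Reagents that add atoms: ethynylmagnesium bromide, C#C[Mg]Br
Why: The ester is aminolysed in the flask to the Weinreb amide, whose chelated tetrahedral adduct with the alkynyl Grignard reagent stops at the ketone (Weinreb ketone synthesis), while the cold acidic quench keeps the liberated amine from adding to the ynone.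

Step 4
Reactants: 8 (7E)-9-hydroxy-7-(TBS-oxymethyl)non-7-en-1-yn-3-one
Product: 9 (2E)-7-oxo-3-(TBS-oxymethyl)non-2-en-8-ynal
Conditions: MnO2 (activated, excess), CH2Cl2, rt
Reagents that add atoms: none
Why: MnO2 oxidises only the allylic alcohol, and under these neutral conditions the enal should keep its double-bond geometry.

Step 5
Reactants: 9 (2E)-7-oxo-3-(TBS-oxymethyl)non-2-en-8-ynal
Product: 10 (2E,8E)-9-(PMB-oxy)-7-oxo-3-(TBS-oxymethyl)nona-2,8-dienal
Conditions: 4-methoxybenzyl alcohol (1.3 equiv), DABCO (10 mol%), CH2Cl2, 0 °C to rt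
Reagents that add atoms: 4-methoxybenzyl alcohol, COc1ccc(CO)cc1
Why: Amine-catalysed oxa-Michael addition of the alcohol to the terminal ynone should give the E alkoxy-enone (vinylogous ester), the β,β-disubstituted enal being too hindered to compete.

Step 6
Reactants: 11 2-(diethoxyphosphoryl)acetic acid; 12 (4S)-4-benzyl-1,3-oxazolidin-2-one
Product: 14 diethyl {2-[(4S)-4-benzyl-2-oxo-1,3-oxazolidin-3-yl]-2-oxoethyl}phosphonate, via mixed pivalic anhydride 13 (not isolated)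
Conditions: t-BuCOCl, Et3N, THF, −20 °C; then 12, LiCl, rt
Reagents that add atoms: none
Why: Mixed-anhydride N-acylation of the oxazolidinone attaches the bought stereocentre to the phosphonate needed for the olefination.

Step 7
Reactants: 10 (2E,8E)-9-(PMB-oxy)-7-oxo-3-(TBS-oxymethyl)nona-2,8-dienal; 14 diethyl {2-[(4S)-4-benzyl-2-oxo-1,3-oxazolidin-3-yl]-2-oxoethyl}phosphonate
Product: 15 (4S)-4-benzyl-3-[(2E,4E,10E)-11-(PMB-oxy)-9-oxo-5-(TBS-oxymethyl)undeca-2,4,10-trienoyl]-1,3-oxazolidin-2-one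
Conditions: LiCl, i-Pr2NEt, MeCN, rt
Reagents that add atoms: none
Why: Masamune–Roush Horner–Wadsworth–Emmons olefination should give the 2E enoyl imide under a base mild enough to leave the vinylogous ester and the existing alkene geometry untouched.

Step 8
Reactants: 15 (4S)-4-benzyl-3-[(2E,4E,10E)-11-(PMB-oxy)-9-oxo-5-(TBS-oxymethyl)undeca-2,4,10-trienoyl]-1,3-oxazolidin-2-one
Product: 16 (4S)-4-benzyl-3-[(2E,4E,8Z,10E)-11-(PMB-oxy)-9-(TES-oxy)-5-(TBS-oxymethyl)undeca-2,4,8,10-tetraenoyl]-1,3-oxazolidin-2-one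
Conditions: Et3SiOTf, Et3N, CH2Cl2, −78 to 0 °C; pentane, filtration through Et3N-deactivated silica; used at once
Reagents that add atoms: triethylsilyl trifluoromethanesulfonate, CC[Si](CC)(CC)OS(=O)(=O)C(F)(F)F
Why: Soft enolisation can occur only at C-8, the one enolisable α-carbon of the vinylogous ester ketone, and should give the Z silyl enol ether, i.e. a Danishefsky-type 1-alkoxy-3-siloxydiene with the chain in the outside position.

Step 9
Reactants: 16 (4S)-4-benzyl-3-[(2E,4E,8Z,10E)-11-(PMB-oxy)-9-(TES-oxy)-5-(TBS-oxymethyl)undeca-2,4,8,10-tetraenoyl]-1,3-oxazolidin-2-one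
Product: 18 (4S)-4-benzyl-3-{[(1R,2S,4aS,8aS)-2-(PMB-oxy)-4-oxo-7-(TBS-oxymethyl)-1,2,3,4,4a,5,6,8a-octahydronaphthalen-1-yl]carbonyl}-1,3-oxazolidin-2-one, via silyl enol ether cycloadduct 17 (not isolated)
Conditions: Me2AlCl (1.5 equiv), CH2Cl2, −78 to −30 °C; then AcOH/THF/H2O, 0 °C
Reagents that add atoms: none
Why: Me2AlCl chelates the two imide carbonyls of 16, locking the enoyl unit s-cis and activating it, and the 1-alkoxy-3-siloxydiene adds across chain C-2=C-3 in a concerted, asynchronous [4+2] cycloaddition (bond C-8 to C-3 leading, C-11 to C-2 following) to give silyl enol ether 17, which mild acid hydrolyses to ketone 18. The closest known reaction type is the auxiliary-controlled, Lewis-acid-promoted intramolecular Diels–Alder reaction of E,E,E-trienimides, joined to the known cycloadditions of Danishefsky-type dienes. Ring B is closed directly as the cyclohexene of the [4+2] event, and ring A is closed at the same time by the four-atom tether (chain C-4 to C-7) between the β-carbon of the dienophile and the diene terminus, a type 1 intramolecular Diels–Alder closure. C-1 and C-8a become trans because the dienophile is E; C-2 (OPMB) and C-4a follow from the 8Z,10E diene with both substituents outside; the trans ring fusion and the cis relation of acyl group and OPMB follow from the endo position of the chelated carbonyl; the absolute sense follows from addition to the enoyl face opposite the benzyl group of the (S)-auxiliary. The step needs endo over exo selectivity and one π-face, both secured by the rigid chelate, and it needs periselectivity for the C-2=C-3 bond, which the tether secures because addition to C-4=C-5 would have to close a four-membered ring.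

Step 10
Reactants: 18 (4S)-4-benzyl-3-{[(1R,2S,4aS,8aS)-2-(PMB-oxy)-4-oxo-7-(TBS-oxymethyl)-1,2,3,4,4a,5,6,8a-octahydronaphthalen-1-yl]carbonyl}-1,3-oxazolidin-2-one
Product: 19 (4S)-4-benzyl-3-{[(1R,2S,4aS,8aS)-2-(PMB-oxy)-4-methylidene-7-(TBS-oxymethyl)-1,2,3,4,4a,5,6,8a-octahydronaphthalen-1-yl]carbonyl}-1,3-oxazolidin-2-one
Conditions: Zn, CH2Br2, TiCl4, THF/CH2Cl2, 0 °C to rt
Reagents that add atoms: dibromomethane, BrCBr
Why: Takai–Lombardo methylenation is non-basic, so the ketone should become the exocyclic alkene without β-elimination of the OPMB group, epimerisation at C-4a or attack on the imide.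

Step 11
Reactants: 19 (4S)-4-benzyl-3-{[(1R,2S,4aS,8aS)-2-(PMB-oxy)-4-methylidene-7-(TBS-oxymethyl)-1,2,3,4,4a,5,6,8a-octahydronaphthalen-1-yl]carbonyl}-1,3-oxazolidin-2-one
Product: 20 S-ethyl (1R,2S,4aS,8aS)-2-(PMB-oxy)-4-methylidene-7-(TBS-oxymethyl)-1,2,3,4,4a,5,6,8a-octahydronaphthalene-1-carbothioate
Conditions: EtSH, n-BuLi, THF, 0 °C
Reagents that add atoms: ethanethiol, CCS
Why: The weakly basic lithium thiolate attacks the exocyclic imide carbonyl selectively (thiolysis of an N-acyloxazolidinone) and releases the auxiliary for recovery without enolising C-1.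

Step 12
Reactants: 20 S-ethyl (1R,2S,4aS,8aS)-2-(PMB-oxy)-4-methylidene-7-(TBS-oxymethyl)-1,2,3,4,4a,5,6,8a-octahydronaphthalene-1-carbothioate
Product: 21 1-[(1R,2S,4aS,8aS)-2-(PMB-oxy)-4-methylidene-7-(TBS-oxymethyl)-1,2,3,4,4a,5,6,8a-octahydronaphthalen-1-yl]ethan-1-one
Conditions: Me2CuLi (from MeLi and CuI), Et2O, −78 to −30 °C
Reagents that add atoms: lithium dimethylcuprate, [Li+].C[Cu-]C
Why: The Gilman reagent transfers one methyl group to the thioester and stops at the ketone (cuprate acylation), with no base strong enough to epimerise C-1.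

Step 13
Reactants: 21 1-[(1R,2S,4aS,8aS)-2-(PMB-oxy)-4-methylidene-7-(TBS-oxymethyl)-1,2,3,4,4a,5,6,8a-octahydronaphthalen-1-yl]ethan-1-one
Product: 23 1-[(1R,2S,4aS,8aS)-2-(PMB-oxy)-4-methylidene-7-(TBS-oxymethyl)-1,2,3,4,4a,5,6,8a-octahydronaphthalen-1-yl]ethenyl trifluoromethanesulfonate, via potassium enolate 22 (not isolated)
Conditions: KN(SiMe3)2 (1.05 equiv), THF, −78 °C; then PhNTf2, −78 to −20 °C
Reagents that add atoms: N-phenylbis(trifluoromethanesulfonimide), O=S(=O)(N(c1ccccc1)S(=O)(=O)C(F)(F)F)C(F)(F)F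
Why: Kinetic deprotonation by the bulky amide base should occur at the methyl group and not at the hindered C-1 methine, and O-triflation of the enolate gives the 1,1-disubstituted vinyl triflate.

Step 14
Reactants: 23 1-[(1R,2S,4aS,8aS)-2-(PMB-oxy)-4-methylidene-7-(TBS-oxymethyl)-1,2,3,4,4a,5,6,8a-octahydronaphthalen-1-yl]ethenyl trifluoromethanesulfonate
Product: 24 1-[(1R,2S,4aS,8aS)-2-hydroxy-4-methylidene-7-(TBS-oxymethyl)-1,2,3,4,4a,5,6,8a-octahydronaphthalen-1-yl]ethenyl trifluoromethanesulfonate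
Conditions: DDQ, CH2Cl2/pH 7 buffer (10:1), 0 °C to rt
Reagents that add atoms: none
Why: Oxidative cleavage of the 4-methoxybenzyl ether by DDQ frees the C-2 hydroxyl group while the TBS ether, the vinyl triflate and the alkenes should stay intact.

Step 15
Reactants: 25 2-[(4S)-2,2-dimethyl-1,3-dioxolan-4-yl]ethan-1-ol
Product: 26 2-[(4S)-2,2-dimethyl-1,3-dioxolan-4-yl]acetaldehyde
Conditions: Dess–Martin periodinane, NaHCO3, CH2Cl2, 0 °C to rt
Reagents that add atoms: none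
Why: Buffered Dess–Martin oxidation of the primary alcohol gives the aldehyde without touching the acetonide or the stereocentre.

Step 16
Reactants: 26 2-[(4S)-2,2-dimethyl-1,3-dioxolan-4-yl]acetaldehyde
Product: 28 2-[(4S)-2,2-dimethyl-1,3-dioxolan-4-yl]prop-2-enal, via Mannich base 27 (not isolated)
Conditions: CH2=NMe2+ I− (2 equiv), Et3N, CH2Cl2, rt
Reagents that add atoms: N,N-dimethylmethyleneiminium iodide, C=[N+](C)C.[I-]
Why: Mannich reaction with Eschenmoser's salt and loss of dimethylamine (α-methylenation of an aldehyde) installs the methylidene group; the stereocentre is not the enolised carbon and is retained.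

Step 17
Reactants: 28 2-[(4S)-2,2-dimethyl-1,3-dioxolan-4-yl]prop-2-enal
Product: 29 2-[(4S)-2,2-dimethyl-1,3-dioxolan-4-yl]prop-2-enoic acid
Conditions: NaClO2, NaH2PO4, 2-methylbut-2-ene, t-BuOH/H2O, 0 °C to rt
Reagents that add atoms: sodium chlorite, [Na+].[O-]Cl=O
Why: Pinnick oxidation converts the enal into the acrylic acid at buffered pH with a hypochlorite scavenger, so the acetonide and the alkene should survive.

Step 18
Reactants: 29 2-[(4S)-2,2-dimethyl-1,3-dioxolan-4-yl]prop-2-enoic acid; 24 1-[(1R,2S,4aS,8aS)-2-hydroxy-4-methylidene-7-(TBS-oxymethyl)-1,2,3,4,4a,5,6,8a-octahydronaphthalen-1-yl]ethenyl trifluoromethanesulfonate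
Product: 31 (1R,2S,4aS,8aS)-4-methylidene-7-(TBS-oxymethyl)-1-{1-[(trifluoromethanesulfonyl)oxy]ethenyl}-1,2,3,4,4a,5,6,8a-octahydronaphthalen-2-yl 2-[(4S)-2,2-dimethyl-1,3-dioxolan-4-yl]prop-2-enoate, via mixed trichlorobenzoic anhydride 30 (not isolated)
Conditions: 2,4,6-trichlorobenzoyl chloride, Et3N, THF, rt; then 24, DMAP, toluene, rt to 40 °C
Reagents that add atoms: none
Why: Yamaguchi esterification acylates the hindered axial C-2 alcohol at oxygen, so both stereocentres are retained, and the vinyl triflate is inert to these conditions.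

Step 19
Reactants: 31 (1R,2S,4aS,8aS)-4-methylidene-7-(TBS-oxymethyl)-1-{1-[(trifluoromethanesulfonyl)oxy]ethenyl}-1,2,3,4,4a,5,6,8a-octahydronaphthalen-2-yl 2-[(4S)-2,2-dimethyl-1,3-dioxolan-4-yl]prop-2-enoate
Product: 33 2-[(1S,2S,4aS,8aS)-2-({2-[(4S)-2,2-dimethyl-1,3-dioxolan-4-yl]prop-2-enoyl}oxy)-4-methylidene-7-(TBS-oxymethyl)-1,2,3,4,4a,5,6,8a-octahydronaphthalen-1-yl]prop-2-enoic acid, via mixed acetic anhydride 32 (not isolated)
Conditions: Pd(OAc)2 (10 mol%), dppf, KOAc, CO (1 atm), DMF, rt to 40 °C; then H2O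
Reagents that add atoms: carbon monoxide, [C-]#[O+]; potassium acetate, CC(=O)[O-].[K+]; water, O
Why: Oxidative addition of zerovalent palladium into the vinyl triflate, CO insertion and capture of the acylpalladium species by acetate give a mixed anhydride that water hydrolyses to the acrylic acid (palladium-catalysed hydroxycarbonylation of an enol triflate), CO insertion being expected to outrun Heck-type addition to the neighbouring acrylate.

Step 20
Reactants: 33 2-[(1S,2S,4aS,8aS)-2-({2-[(4S)-2,2-dimethyl-1,3-dioxolan-4-yl]prop-2-enoyl}oxy)-4-methylidene-7-(TBS-oxymethyl)-1,2,3,4,4a,5,6,8a-octahydronaphthalen-1-yl]prop-2-enoic acid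
Product: 35 2-[(1S,2S,4aS,8aS)-2-{[(3S)-3,4-dihydroxy-2-methylidenebutanoyl]oxy}-7-(hydroxymethyl)-4-methylidene-1,2,3,4,4a,5,6,8a-octahydronaphthalen-1-yl]prop-2-enoic acid, via desilylated acetonide 34 (not isolated)
Conditions: AcOH/H2O (4:1), rt to 35 °C
Reagents that add atoms: none
Why: Aqueous acetic acid hydrolyses first the primary allylic TBS ether and then the terminal acetonide (acid-catalysed solvolysis) and should leave the esters, the alkenes and all stereocentres unchanged.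

**Compound list**

1 | 4-(TBS-oxy)but-2-yn-1-ol | OCC#CCO[Si](C)(C)C(C)(C)C | starting material
2 | sodium 2,2-bis(2-methoxyethoxy)-3-(TBS-oxymethyl)-2,5-dihydro-1,2-oxaluminol-2-uide (cyclic vinylalanate) | [Na+].COCCO[Al-]1(OCCOC)OCC=C1CO[Si](C)(C)C(C)(C)C | intermediate
3 | (2Z)-4-(TBS-oxy)-3-iodobut-2-en-1-ol | OC/C=C(\I)CO[Si](C)(C)C(C)(C)C | intermediate
4 | methyl but-3-enoate | C=CCC(=O)OC | starting material
5 | methyl 4-(9-borabicyclo[3.3.1]nonan-9-yl)butanoate | COC(=O)CCCB1C2CCCC1CCC2 | intermediate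
6 | methyl (5E)-7-hydroxy-5-(TBS-oxymethyl)hept-5-enoate | OC/C=C(\CCCC(=O)OC)CO[Si](C)(C)C(C)(C)C | intermediate
7 | (5E)-7-hydroxy-N-methoxy-N-methyl-5-(TBS-oxymethyl)hept-5-enamide | OC/C=C(\CCCC(=O)N(C)OC)CO[Si](C)(C)C(C)(C)C | intermediate
8 | (7E)-9-hydroxy-7-(TBS-oxymethyl)non-7-en-1-yn-3-one | OC/C=C(\CCCC(=O)C#C)CO[Si](C)(C)C(C)(C)C | intermediate
9 | (2E)-7-oxo-3-(TBS-oxymethyl)non-2-en-8-ynal | O=C/C=C(\CCCC(=O)C#C)CO[Si](C)(C)C(C)(C)C | intermediate
10 | (2E,8E)-9-(PMB-oxy)-7-oxo-3-(TBS-oxymethyl)nona-2,8-dienal | O=C/C=C(\CCCC(=O)/C=C/OCc1ccc(OC)cc1)CO[Si](C)(C)C(C)(C)C | intermediate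
11 | 2-(diethoxyphosphoryl)acetic acid | CCOP(=O)(CC(=O)O)OCC | starting material
12 | (4S)-4-benzyl-1,3-oxazolidin-2-one | O=C1OC[C@H](Cc2ccccc2)N1 | starting material
13 | 2-(diethoxyphosphoryl)acetic pivalic anhydride | CCOP(=O)(CC(=O)OC(=O)C(C)(C)C)OCC | intermediate
14 | diethyl {2-[(4S)-4-benzyl-2-oxo-1,3-oxazolidin-3-yl]-2-oxoethyl}phosphonate | CCOP(=O)(CC(=O)N1[C@@H](Cc2ccccc2)COC1=O)OCC | intermediate
15 | (4S)-4-benzyl-3-[(2E,4E,10E)-11-(PMB-oxy)-9-oxo-5-(TBS-oxymethyl)undeca-2,4,10-trienoyl]-1,3-oxazolidin-2-one | O=C1OC[C@H](Cc2ccccc2)N1C(=O)/C=C/C=C(/CO[Si](C)(C)C(C)(C)C)CCCC(=O)/C=C/OCc1ccc(OC)cc1 | intermediate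
16 | (4S)-4-benzyl-3-[(2E,4E,8Z,10E)-11-(PMB-oxy)-9-(TES-oxy)-5-(TBS-oxymethyl)undeca-2,4,8,10-tetraenoyl]-1,3-oxazolidin-2-one | O=C1OC[C@H](Cc2ccccc2)N1C(=O)/C=C/C=C(/CO[Si](C)(C)C(C)(C)C)CC/C=C(\O[Si](CC)(CC)CC)/C=C/OCc1ccc(OC)cc1 | intermediate
17 | (4S)-4-benzyl-3-{[(1R,2S,4aS,8aS)-2-(PMB-oxy)-4-(TES-oxy)-7-(TBS-oxymethyl)-1,2,4a,5,6,8a-hexahydronaphthalen-1-yl]carbonyl}-1,3-oxazolidin-2-one | O=C1OC[C@H](Cc2ccccc2)N1C(=O)[C@@H]3[C@H]4C=C(CO[Si](C)(C)C(C)(C)C)CC[C@@H]4C(O[Si](CC)(CC)CC)=C[C@@H]3OCc3ccc(OC)cc3 | intermediate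
18 | (4S)-4-benzyl-3-{[(1R,2S,4aS,8aS)-2-(PMB-oxy)-4-oxo-7-(TBS-oxymethyl)-1,2,3,4,4a,5,6,8a-octahydronaphthalen-1-yl]carbonyl}-1,3-oxazolidin-2-one | O=C1OC[C@H](Cc2ccccc2)N1C(=O)[C@@H]3[C@H]4C=C(CO[Si](C)(C)C(C)(C)C)CC[C@@H]4C(=O)C[C@@H]3OCc3ccc(OC)cc3 | intermediate
19 | (4S)-4-benzyl-3-{[(1R,2S,4aS,8aS)-2-(PMB-oxy)-4-methylidene-7-(TBS-oxymethyl)-1,2,3,4,4a,5,6,8a-octahydronaphthalen-1-yl]carbonyl}-1,3-oxazolidin-2-one | O=C1OC[C@H](Cc2ccccc2)N1C(=O)[C@@H]3[C@H]4C=C(CO[Si](C)(C)C(C)(C)C)CC[C@@H]4C(=C)C[C@@H]3OCc3ccc(OC)cc3 | intermediate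
20 | S-ethyl (1R,2S,4aS,8aS)-2-(PMB-oxy)-4-methylidene-7-(TBS-oxymethyl)-1,2,3,4,4a,5,6,8a-octahydronaphthalene-1-carbothioate | CCSC(=O)[C@@H]1[C@H]2C=C(CO[Si](C)(C)C(C)(C)C)CC[C@@H]2C(=C)C[C@@H]1OCc1ccc(OC)cc1 | intermediate
21 | 1-[(1R,2S,4aS,8aS)-2-(PMB-oxy)-4-methylidene-7-(TBS-oxymethyl)-1,2,3,4,4a,5,6,8a-octahydronaphthalen-1-yl]ethan-1-one | CC(=O)[C@@H]1[C@H]2C=C(CO[Si](C)(C)C(C)(C)C)CC[C@@H]2C(=C)C[C@@H]1OCc1ccc(OC)cc1 | intermediate
22 | potassium 1-[(1R,2S,4aS,8aS)-2-(PMB-oxy)-4-methylidene-7-(TBS-oxymethyl)-1,2,3,4,4a,5,6,8a-octahydronaphthalen-1-yl]ethen-1-olate | [K+].[O-]C(=C)[C@@H]1[C@H]2C=C(CO[Si](C)(C)C(C)(C)C)CC[C@@H]2C(=C)C[C@@H]1OCc1ccc(OC)cc1 | intermediate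
23 | 1-[(1R,2S,4aS,8aS)-2-(PMB-oxy)-4-methylidene-7-(TBS-oxymethyl)-1,2,3,4,4a,5,6,8a-octahydronaphthalen-1-yl]ethenyl trifluoromethanesulfonate | C=C(OS(=O)(=O)C(F)(F)F)[C@@H]1[C@H]2C=C(CO[Si](C)(C)C(C)(C)C)CC[C@@H]2C(=C)C[C@@H]1OCc1ccc(OC)cc1 | intermediate
24 | 1-[(1R,2S,4aS,8aS)-2-hydroxy-4-methylidene-7-(TBS-oxymethyl)-1,2,3,4,4a,5,6,8a-octahydronaphthalen-1-yl]ethenyl trifluoromethanesulfonate | C=C(OS(=O)(=O)C(F)(F)F)[C@@H]1[C@H]2C=C(CO[Si](C)(C)C(C)(C)C)CC[C@@H]2C(=C)C[C@@H]1O | intermediate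
25 | 2-[(4S)-2,2-dimethyl-1,3-dioxolan-4-yl]ethan-1-ol | OCC[C@H]1COC(C)(C)O1 | starting material
26 | 2-[(4S)-2,2-dimethyl-1,3-dioxolan-4-yl]acetaldehyde | O=CC[C@H]1COC(C)(C)O1 | intermediate
27 | 3-(dimethylamino)-2-[(4S)-2,2-dimethyl-1,3-dioxolan-4-yl]propanal (both C-2 epimers) | CN(C)CC(C=O)[C@H]1COC(C)(C)O1 | intermediate
28 | 2-[(4S)-2,2-dimethyl-1,3-dioxolan-4-yl]prop-2-enal | C=C(C=O)[C@H]1COC(C)(C)O1 | intermediate
29 | 2-[(4S)-2,2-dimethyl-1,3-dioxolan-4-yl]prop-2-enoic acid | C=C(C(=O)O)[C@H]1COC(C)(C)O1 | intermediate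
30 | 2-[(4S)-2,2-dimethyl-1,3-dioxolan-4-yl]prop-2-enoic 2,4,6-trichlorobenzoic anhydride | C=C(C(=O)OC(=O)c1c(Cl)cc(Cl)cc1Cl)[C@H]1COC(C)(C)O1 | intermediate
31 | (1R,2S,4aS,8aS)-4-methylidene-7-(TBS-oxymethyl)-1-{1-[(trifluoromethanesulfonyl)oxy]ethenyl}-1,2,3,4,4a,5,6,8a-octahydronaphthalen-2-yl 2-[(4S)-2,2-dimethyl-1,3-dioxolan-4-yl]prop-2-enoate | C=C(OS(=O)(=O)C(F)(F)F)[C@@H]1[C@H]2C=C(CO[Si](C)(C)C(C)(C)C)CC[C@@H]2C(=C)C[C@@H]1OC(=O)C(=C)[C@H]1COC(C)(C)O1 | intermediate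
32 | acetic 2-[(1S,2S,4aS,8aS)-2-({2-[(4S)-2,2-dimethyl-1,3-dioxolan-4-yl]prop-2-enoyl}oxy)-4-methylidene-7-(TBS-oxymethyl)-1,2,3,4,4a,5,6,8a-octahydronaphthalen-1-yl]prop-2-enoic anhydride | C=C(C(=O)OC(C)=O)[C@@H]1[C@H]2C=C(CO[Si](C)(C)C(C)(C)C)CC[C@@H]2C(=C)C[C@@H]1OC(=O)C(=C)[C@H]1COC(C)(C)O1 | intermediate
33 | 2-[(1S,2S,4aS,8aS)-2-({2-[(4S)-2,2-dimethyl-1,3-dioxolan-4-yl]prop-2-enoyl}oxy)-4-methylidene-7-(TBS-oxymethyl)-1,2,3,4,4a,5,6,8a-octahydronaphthalen-1-yl]prop-2-enoic acid | C=C(C(=O)O)[C@@H]1[C@H]2C=C(CO[Si](C)(C)C(C)(C)C)CC[C@@H]2C(=C)C[C@@H]1OC(=O)C(=C)[C@H]1COC(C)(C)O1 | intermediate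
34 | 2-[(1S,2S,4aS,8aS)-2-({2-[(4S)-2,2-dimethyl-1,3-dioxolan-4-yl]prop-2-enoyl}oxy)-7-(hydroxymethyl)-4-methylidene-1,2,3,4,4a,5,6,8a-octahydronaphthalen-1-yl]prop-2-enoic acid | C=C(C(=O)O)[C@@H]1[C@H]2C=C(CO)CC[C@@H]2C(=C)C[C@@H]1OC(=O)C(=C)[C@H]1COC(C)(C)O1 | intermediate
35 | 2-[(1S,2S,4aS,8aS)-2-{[(3S)-3,4-dihydroxy-2-methylidenebutanoyl]oxy}-7-(hydroxymethyl)-4-methylidene-1,2,3,4,4a,5,6,8a-octahydronaphthalen-1-yl]prop-2-enoic acid | C=C(C(=O)O)[C@@H]1[C@H]2C=C(CO)CC[C@@H]2C(=C)C[C@@H]1OC(=O)C(=C)[C@H](O)CO | target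

**Step count and risks**

Total step count: 20. Longest linear sequence: 16 steps (steps 1–5, 7–14 and 18–20); steps 6 and 15–17 are side branches.

Steps most likely to fail:

Step 9. The Lewis acid may strip the silyl enol ether or the PMB enol ether before cycloaddition, the addition may become stepwise and stop after the first C–C bond, or endo and facial control may be insufficient. The fallback sets out from 15 and comes back at 18, and builds ring B by two conjugate additions instead of a cycloaddition. Kinetic deprotonation of 15 at C-8 with LiN(SiMe3)2 (THF, −78 °C) gives the cross-conjugated lithium dienolate, which should add to C-3 of the lithium-chelated enoyl imide (6-exo Michael addition, ring A) and give after a cold quench (4S)-4-benzyl-3-{[(1S,6S)-6-[(2E)-3-(PMB-oxy)prop-2-enoyl]-3-(TBS-oxymethyl)cyclohex-2-en-1-yl]acetyl}-1,3-oxazolidin-2-one F1. Soft enolisation of the imide in F1 with TiCl4 and i-Pr2NEt (CH2Cl2, −78 °C) should then close ring B by 6-endo Michael addition of the titanium enolate to the alkoxy-enone, with protonation at low temperature to keep the OPMB group, giving 18 (double Michael annulation).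

Step 19. The vinylpalladium intermediate may add to the acrylate alkene of the C-2 ester (Heck-type cyclisation) before CO insertion. The fallback sets out from 23 and comes back at 34, and moves the carbonylation ahead of the esterification. Carbonylation of 23 (Pd(OAc)2, dppf, CO, Et3N, 2-(trimethylsilyl)ethanol, DMF) should give 2-(trimethylsilyl)ethyl 2-[(1S,2S,4aS,8aS)-2-(PMB-oxy)-4-methylidene-7-(TBS-oxymethyl)-1,2,3,4,4a,5,6,8a-octahydronaphthalen-1-yl]prop-2-enoate F2. DDQ as in step 14 gives the C-2 alcohol 2-(trimethylsilyl)ethyl 2-[(1S,2S,4aS,8aS)-2-hydroxy-4-methylidene-7-(TBS-oxymethyl)-1,2,3,4,4a,5,6,8a-octahydronaphthalen-1-yl]prop-2-enoate F3, and esterification with 29 as in step 18 gives the diester 2-(trimethylsilyl)ethyl 2-[(1S,2S,4aS,8aS)-2-({2-[(4S)-2,2-dimethyl-1,3-dioxolan-4-yl]prop-2-enoyl}oxy)-4-methylidene-7-(TBS-oxymethyl)-1,2,3,4,4a,5,6,8a-octahydronaphthalen-1-yl]prop-2-enoate F4. Bu4NF (THF, 0 °C) then cleaves the silylethyl ester and the TBS ether to give 34, which the acid of step 20 converts into 35.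

Step 13. The base may deprotonate the C-1 methine, whose hydrogen is anti-periplanar to the axial OPMB group, leading to loss of the alkoxy group or a regioisomeric triflate, or it may eliminate the terminal vinyl triflate to an alkyne. The fallback sets out from 21 and comes back at 33, and replaces enolate triflation by a Barton vinyl iodide synthesis. Hydrazine hydrate (Et3N, EtOH) gives the hydrazone 1-[(1S,2S,4aS,8aS)-2-(PMB-oxy)-4-methylidene-7-(TBS-oxymethyl)-1,2,3,4,4a,5,6,8a-octahydronaphthalen-1-yl]ethan-1-one hydrazone F5, and I2 with 1,1,3,3-tetramethylguanidine (THF, 0 °C) gives (1R,2S,4aS,8aS)-1-(1-iodoethenyl)-2-(PMB-oxy)-4-methylidene-7-(TBS-oxymethyl)-1,2,3,4,4a,5,6,8a-octahydronaphthalene F6. DDQ as in step 14 gives (1R,2S,4aS,8aS)-1-(1-iodoethenyl)-4-methylidene-7-(TBS-oxymethyl)-1,2,3,4,4a,5,6,8a-octahydronaphthalen-2-ol F7, esterification with 29 as in step 18 gives (1R,2S,4aS,8aS)-1-(1-iodoethenyl)-4-methylidene-7-(TBS-oxymethyl)-1,2,3,4,4a,5,6,8a-octahydronaphthalen-2-yl 2-[(4S)-2,2-dimethyl-1,3-dioxolan-4-yl]prop-2-enoate F8, and carbonylation of F8 under the conditions of step 19 gives 33.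

**Further compounds**

F1 | step 9 | (4S)-4-benzyl-3-{[(1S,6S)-6-[(2E)-3-(PMB-oxy)prop-2-enoyl]-3-(TBS-oxymethyl)cyclohex-2-en-1-yl]acetyl}-1,3-oxazolidin-2-one | O=C1OC[C@H](Cc2ccccc2)N1C(=O)C[C@H]3C=C(CO[Si](C)(C)C(C)(C)C)CC[C@@H]3C(=O)/C=C/OCc3ccc(OC)cc3
F2 | step 19 | 2-(trimethylsilyl)ethyl 2-[(1S,2S,4aS,8aS)-2-(PMB-oxy)-4-methylidene-7-(TBS-oxymethyl)-1,2,3,4,4a,5,6,8a-octahydronaphthalen-1-yl]prop-2-enoate | C=C(C(=O)OCC[Si](C)(C)C)[C@@H]1[C@H]2C=C(CO[Si](C)(C)C(C)(C)C)CC[C@@H]2C(=C)C[C@@H]1OCc1ccc(OC)cc1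
F3 | step 19 | 2-(trimethylsilyl)ethyl 2-[(1S,2S,4aS,8aS)-2-hydroxy-4-methylidene-7-(TBS-oxymethyl)-1,2,3,4,4a,5,6,8a-octahydronaphthalen-1-yl]prop-2-enoate | C=C(C(=O)OCC[Si](C)(C)C)[C@@H]1[C@H]2C=C(CO[Si](C)(C)C(C)(C)C)CC[C@@H]2C(=C)C[C@@H]1O
F4 | step 19 | 2-(trimethylsilyl)ethyl 2-[(1S,2S,4aS,8aS)-2-({2-[(4S)-2,2-dimethyl-1,3-dioxolan-4-yl]prop-2-enoyl}oxy)-4-methylidene-7-(TBS-oxymethyl)-1,2,3,4,4a,5,6,8a-octahydronaphthalen-1-yl]prop-2-enoate | C=C(C(=O)OCC[Si](C)(C)C)[C@@H]1[C@H]2C=C(CO[Si](C)(C)C(C)(C)C)CC[C@@H]2C(=C)C[C@@H]1OC(=O)C(=C)[C@H]1COC(C)(C)O1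
F5 | step 13 | 1-[(1S,2S,4aS,8aS)-2-(PMB-oxy)-4-methylidene-7-(TBS-oxymethyl)-1,2,3,4,4a,5,6,8a-octahydronaphthalen-1-yl]ethan-1-one hydrazone | CC(=NN)[C@@H]1[C@H]2C=C(CO[Si](C)(C)C(C)(C)C)CC[C@@H]2C(=C)C[C@@H]1OCc1ccc(OC)cc1
F6 | step 13 | (1R,2S,4aS,8aS)-1-(1-iodoethenyl)-2-(PMB-oxy)-4-methylidene-7-(TBS-oxymethyl)-1,2,3,4,4a,5,6,8a-octahydronaphthalene | C=C(I)[C@@H]1[C@H]2C=C(CO[Si](C)(C)C(C)(C)C)CC[C@@H]2C(=C)C[C@@H]1OCc1ccc(OC)cc1
F7 | step 13 | (1R,2S,4aS,8aS)-1-(1-iodoethenyl)-4-methylidene-7-(TBS-oxymethyl)-1,2,3,4,4a,5,6,8a-octahydronaphthalen-2-ol | C=C(I)[C@@H]1[C@H]2C=C(CO[Si](C)(C)C(C)(C)C)CC[C@@H]2C(=C)C[C@@H]1O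
F8 | step 13 | (1R,2S,4aS,8aS)-1-(1-iodoethenyl)-4-methylidene-7-(TBS-oxymethyl)-1,2,3,4,4a,5,6,8a-octahydronaphthalen-2-yl 2-[(4S)-2,2-dimethyl-1,3-dioxolan-4-yl]prop-2-enoate | C=C(I)[C@@H]1[C@H]2C=C(CO[Si](C)(C)C(C)(C)C)CC[C@@H]2C(=C)C[C@@H]1OC(=O)C(=C)[C@H]1COC(C)(C)O1
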